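# Proposed synthesis of CNP0185847.3 (29): enolate aldol onto an epoxy aldehyde with in-flask Payne shift

## Analysis of the target

Numbering used throughout: ring C1–C10 with the alkene C1=C10 (methyl C14 on C10), ketone C9, C8, spiro carbon C7, C6, oxirane carbons C5 and C4 (C4 carries C15H2OAc), C3, C2; the exocyclic oxirane carbon C11 carries methyl C13 and C12H2OAc.

Target 29 is a germacrane: a ten-membered carbocycle with an (E)-enone (C1=C10–C9=O), a ring-fused trisubstituted oxirane at C4–C5, a spiro tetrasubstituted oxirane at C7–C11, and primary acetates on C15 and C12. It has four stereocentres, (4R,5R,7S,11R). C4 and C5 are contiguous, with the ring bonds C3–C4 and C5–C6 cis on the oxirane. C7 and C11 are contiguous, with C8 and C12 cis on the spiro oxirane; the two pairs are 1,3-related through C6, and three of the four centres are fully substituted. The C9 ketone has the C7 oxirane in the β,γ-position, so base opens it by elimination through C8. Any intermediate with a C7 carbonyl stands in the same relation to the C4–C5 oxirane, both oxiranes are acid-labile, and a C7 carbonyl cannot coexist with a C9 carbonyl (enolised 1,3-dicarbonyl). The difficulties are the medium ring with its (E)-trisubstituted alkene and the relay of configuration between two oxiranes that share no rigid framework before the ring exists. The strategy rests on one feature: O15–C15–C4(–O–)C5 is a 2,3-epoxy alcohol, the Payne isomer of a C5 alkoxide flanked by a C4–C15 oxirane. C5 is also 1,3 to the oxygen on C7, so the C5–C6 bond is an aldol bond between a C7 methyl ketone and a C5 aldehyde.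

## Retrosynthetic reasoning

**29 back to 26.** The C9 ketone is made last (29 from 28), because only then does the base-labile β,γ-epoxy enone appear, and under neutral conditions. The two acetates come from the triol 27. Triol 27 comes from reduction of the bridged epoxy lactone 26, whose lactone carbonyl is C12 and whose ring oxygen is O9.

**26 back to 24 (C7–C11 and C11–O).** The spiro oxirane is cut at C7–C11 and C11–O, a Darzens disconnection carried by an ester tether on O9 (24 to 25 to 26). This was preferred to an untethered addition to C7: the three-atom bridge O9–C12–C11 can reach C7 only from the side of O9, and the oxirane must then be cis-fused on the lactone. A single carbinol centre at C9, later erased, therefore fixes both C7 and C11. The forward reaction has to generate the ester enolate without base, because ketone 24 has leaving groups β to both of its α-carbons.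

**24 back to 19 (oxidation levels at C7 and C9).** C9 must be a (9R)-carbinol for the tether, and C7 must not be a carbonyl while C9 is one. So 24 comes from 23, 22 and 21 by acylation, desilylation and oxidation, and the (9R)-alcohol 21 comes from reagent-controlled reduction of enone 20. Enone 20 is the oxidation product of the ring-closure product 19, so the facial outcome of the ring closure does not matter.

**19 back to 18 (C9–C10).** The ring is opened at C9–C10, between an aldehyde carbon and an alkenyl iodide carbon (Nozaki–Hiyama–Kishi closure). This bond was chosen because the (E)-alkene geometry is then fixed before cyclisation, the coupling tolerates the oxirane and the acetate, and it addresses only the aldehyde.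

**18 back to 14.** Aldehyde 18 comes from acetal 17, which comes from 16 and 15 by silylation and reduction of the C7 ketone. Acetate 15 comes from the primary alcohol 14. These steps only park C7 at the alcohol level and protect O15.

**14 back to 10 and 11 (C5–C6 and the Payne shift).** Reversing the Payne shift in 14 gives the C5 alkoxide 13 beside a C4–C15 oxirane. Cutting C5–C6 of 13 gives the enolate 12 of methyl ketone 11 and the epoxy aldehyde 10. The cut divides the chain into two pieces of similar size, uses a commercial ketone, and reduces the C4/C5 problem to one quaternary centre from a Sharpless epoxidation plus one facial choice at an aldehyde.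

**10 back to 1 and 5.** Aldehyde 10 comes from epoxy alcohol 9, the Sharpless product of the 2-substituted allyl alcohol 8. Alcohol 8 comes from acrylate 7, made by methylenation of phosphonate 6, the alkylation product of 5 with iodide 4. Iodide 4 comes from alcohol 3, and 3 from alkyne 1 by hydrozirconation and iodination. The iodoalkene is made at the outset because hydrozirconation after fragment union would not spare a ketone or the oxiranes.

## Alternatives that were turned down

**Alternative 1: ring contraction with loss of a sulfonyl bridge.**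
- Disconnection: C4=C5 is the ring-forming alkene, made from an eleven-membered ring in which a sulfonyl group bridges C4 and C5 and one flanking carbon carries chlorine; both oxiranes are deferred.
- Forward key step: base-induced Ramberg–Bäcklund reaction (1,3-elimination to an episulfone, then extrusion) gives the ten-membered triene A1, with C9 ketal and PMB ethers on C12 and C15.
- For: it avoids direct closure of a ten-membered ring, and A1 holds every carbon. Its two allylic ethers could, after deprotection, direct two reagent-controlled Sharpless epoxidations, so on absolute control of each oxirane taken alone it is as strong as the chosen route.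
- Against: A1 has no stereocentre, so all four must be made late on a flexible triene. The C4=C5 geometry from this reaction in a medium ring is not reliably ring-cis, the tetrasubstituted C7=C11 geometry needs its own solution, three alkenes must be told apart, and the ketal and PMB groups must be removed in the presence of two oxiranes.
- Comparison: the chosen route is longer in redox and protecting-group steps at C7 and C9, but it fixes the ring-cis C4–C5 oxirane by a stereospecific shift before the ring exists and fixes C7/C11 by a geometric constraint.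

**Alternative 2: tethered Darzens reaction as the organising step.**
- Disconnection: C7–C11 and C11–O, from a dichloropropanoate on O9 of a preformed ten-membered C7 ketone that already holds the C4–C5 oxirane.
- Forward key step: samarium-mediated reduction of the dichloro ester to a chloro enolate, transannular addition to C7 and oxirane closure give the bridged epoxy lactone A2.
- For: C7 and C11 are set together and unambiguously, without base. On this point it is exactly as strong as the chosen route, because A2 is the same compound as 26 and the chosen route uses this operation at steps 19 and 20.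
- Against: as the strategy-defining step it leaves open how the ring, the (9R)-carbinol and the ring-cis oxirane are made, which are the harder parts.
- Comparison: the chosen strategy keeps this step and adds a convergent, stereodefined solution for C4/C5 and for the open-chain cyclisation precursor.

**Alternative 3: fragmentation of a [2+2] photoadduct.**
- Disconnection: both ring alkenes arise by cleaving C1–C4 and C5–C10 of a cyclobutane-containing tricycle built by enone–cyclobutene photocycloaddition on a chiral-pool cyclohexenone.
- Forward key step: heating opens the tricycle to the cyclodecadienone A3, with (E)-enone, ring-cis C4=C5, a silyl ether on C7 and a silyl ether on C15.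
- For: it is clearly stronger in step economy for the carbocycle. There is no macrocyclisation, and both alkene geometries follow from a concerted process.
- Against: A3 is a cyclodeca-1,5-diene and can undergo Cope rearrangement at the temperature of its formation. Its only stereocentre (C7) is destroyed on the way to the spiro oxirane, and oxidising C7 beside the C9 ketone gives a 1,3-diketone. The C11–C13 unit must still be added with control of two fully substituted centres, which requires C9 to be taken back to a carbinol. Regiocontrol and scale of the photocycloaddition are further burdens.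
- Comparison: the chosen route pays with a longer linear sequence, but every stereocentre has a defined origin: Sharpless epoxidation, chelate-controlled aldol, reagent-controlled reduction, and the bridging constraint.

Key step: step 8

Remarks on the chemistry (assumptions): the C1–C10 unit is carried as the (E)-iodoalkene from step 1 and not as an alkyne. The C7 carbinol of 16–23 is a mixture of epimers, and 19 is also a mixture at C9; both centres are later erased or reset, so their SMILES leave them open. Ketone 11 is kept in slight excess over base in step 8 so that no free amide base meets the iodoalkene.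

## Route

Step 1
Reactants: 1 pent-3-yn-1-ol
Product: 3 (E)-4-iodopent-3-en-1-ol, via bis-zirconated alkenylzirconocene 2 (not isolated)
Conditions: Cp2Zr(H)Cl (2.5 equiv), THF, rt to 40 °C; then I2, 0 °C
Reagents that add atoms: iodine, [I][I]
Why: Hydrozirconation is a syn addition of Zr–H; one equivalent of reagent is consumed by the hydroxyl group, and with excess reagent the regioisomers equilibrate to the less hindered alkenylzirconocene with zirconium on the methyl-bearing carbon C10, so that iodinolysis with retention gives the (E)-2-iodoalkene.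

Step 2
Reactants: 3 (E)-4-iodopent-3-en-1-ol
Product: 4 (E)-2,5-diiodopent-2-ene
Conditions: I2, PPh3, imidazole, CH2Cl2, 0 °C to rt
Reagents that add atoms: iodine, [I][I]
Why: Appel-type iodination converts the primary alcohol into the primary iodide by SN2 displacement of the oxyphosphonium group; the alkenyl iodide is inert.

Step 3
Reactants: 5 triethyl phosphonoacetate; 4 (E)-2,5-diiodopent-2-ene
Product: 6 ethyl (E)-2-(diethoxyphosphoryl)-6-iodohept-5-enoate (racemic)
Conditions: NaH, DMF, 0 °C; then 4, 50 °C (5 in excess)
Reagents that add atoms: none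
Why: C-alkylation of the stabilised phosphonoacetate anion with a primary iodide (SN2); the weakly basic anion limits elimination and an excess of 5 limits dialkylation.

Step 4
Reactants: 6 ethyl (E)-2-(diethoxyphosphoryl)-6-iodohept-5-enoate
Product: 7 ethyl (E)-6-iodo-2-methylidenehept-5-enoate
Conditions: aq. HCHO (37%), K2CO3, THF–H2O, 40 °C
Reagents that add atoms: formaldehyde, C=O
Why: Horner–Wadsworth–Emmons methylenation of an α-alkyl phosphonoacetate with formaldehyde in aqueous carbonate is a standard route to 2-substituted acrylates.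

Step 5
Reactants: 7 ethyl (E)-6-iodo-2-methylidenehept-5-enoate
Product: 8 (E)-6-iodo-2-methylidenehept-5-en-1-ol
Conditions: iBu2AlH (2.2 equiv), CH2Cl2, −78 °C; aq. potassium sodium tartrate
Reagents that add atoms: none
Why: iBu2AlH reduces the enoate 1,2 to the allylic alcohol at −78 °C without touching the alkenyl iodide.

Step 6
Reactants: 8 (E)-6-iodo-2-methylidenehept-5-en-1-ol
Product: 9 (R)-{2-[(E)-4-iodopent-3-en-1-yl]oxiran-2-yl}methanol
Conditions: Ti(OiPr)4 (10 mol%), D-(−)-diisopropyl tartrate (12 mol%), tBuOOH, 4 Å molecular sieves, CH2Cl2, −20 °C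
Reagents that add atoms: tert-butyl hydroperoxide, CC(C)(C)OO
Why: Sharpless asymmetric epoxidation of a 2-substituted allyl alcohol; the D-tartrate complex delivers oxygen to the face that gives the (R)-oxirane, which sets C4 (inverted in step 8), and only the alkene of the titanium-bound allylic alcohol is epoxidised.

Step 7
Reactants: 9 (R)-{2-[(E)-4-iodopent-3-en-1-yl]oxiran-2-yl}methanol
Product: 10 (S)-2-[(E)-4-iodopent-3-en-1-yl]oxirane-2-carbaldehyde
Conditions: Dess–Martin periodinane, NaHCO3, CH2Cl2, 0 °C to rt; used crude
Reagents that add atoms: none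
Why: Buffered Dess–Martin oxidation of the primary alcohol; the α-carbon is quaternary, so the aldehyde cannot epimerise (the descriptor changes only because the priorities change).

Step 8
Reactants: 11 4,4-dimethoxybutan-2-one; 10 (S)-2-[(E)-4-iodopent-3-en-1-yl]oxirane-2-carbaldehyde
Product: 14 1-{(2R,3R)-3-(hydroxymethyl)-3-[(E)-4-iodopent-3-en-1-yl]oxiran-2-yl}-4,4-dimethoxybutan-2-one, via bromomagnesium enolate 12 (not isolated), via bromomagnesium (4S,5R)-aldolate 13 (not isolated)
Conditions: LiN(iPr)2, THF, −78 °C; MgBr2·OEt2, −78 °C; 10, −78 °C, then −20 °C; sat. aq. NH4Cl at −40 °C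
Reagents that add atoms: none
Why: LiN(iPr)2 removes a methyl proton of 11 under kinetic control, and MgBr2·OEt2 turns the lithium enolate into the bromomagnesium enolate 12. Enolate 12 adds through C6 to the aldehyde carbon C5 of 10 and forms the C5–C6 bond; the closest known reaction type is the chelation-controlled addition of metal enolates to α,β-epoxy aldehydes. Magnesium bridges the aldehyde oxygen and the oxirane oxygen, so the carbonyl lies over the three-membered ring and the enolate enters past the oxirane CH2 (C15), away from the C3 chain, which sets C5 and gives the (4S,5R)-aldolate 13. On warming, the C5 alkoxide attacks C4 from the side opposite the oxirane C–O bond (3-exo-tet, the Payne rearrangement of a 2,3-epoxy alkoxide), closing the new C4–O–C5 oxirane and releasing the C15 alkoxide. C4, set as (S) by the Sharpless step, is inverted to (R) with C3 and C6 cis on the new ring, while C5 keeps its configuration. The equilibrium should lie on the side of the trisubstituted oxirane and the primary alkoxide. The step needs methyl-side enolisation, the chelate-controlled face at C5, and survival of the β,γ-epoxy ketone; the magnesium counter-ion and the cold, mildly acidic quench serve the last two.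

Step 9
Reactants: 14 1-{(2R,3R)-3-(hydroxymethyl)-3-[(E)-4-iodopent-3-en-1-yl]oxiran-2-yl}-4,4-dimethoxybutan-2-one
Product: 15 {(2R,3R)-3-(4,4-dimethoxy-2-oxobutyl)-2-[(E)-4-iodopent-3-en-1-yl]oxiran-2-yl}methyl acetate
Conditions: Ac2O, pyridine, CH2Cl2, 0 °C
Reagents that add atoms: acetic anhydride, CC(=O)OC(C)=O
Why: Acetylation of the primary alcohol under weakly basic conditions at 0 °C should leave the β,γ-epoxy ketone intact; any cyclic hemiketal form of 14 equilibrates with the open hydroxy ketone, which is the species acylated.

Step 10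
Reactants: 15 {(2R,3R)-3-(4,4-dimethoxy-2-oxobutyl)-2-[(E)-4-iodopent-3-en-1-yl]oxiran-2-yl}methyl acetate
Product: 16 {(2R,3R)-3-(2-hydroxy-4,4-dimethoxybutyl)-2-[(E)-4-iodopent-3-en-1-yl]oxiran-2-yl}methyl acetate (C7 epimers)
Conditions: NaBH4, MeOH–THF, −40 °C
Reagents that add atoms: none
Why: Borohydride reduction of the ketone in the presence of the acetate; taking C7 to the alcohol level ends the base sensitivity of the β,γ-epoxy ketone and avoids a C7/C9 dicarbonyl later, and the new centre need not be controlled because it is reoxidised in step 18.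

Step 11
Reactants: 16 {(2R,3R)-3-(2-hydroxy-4,4-dimethoxybutyl)-2-[(E)-4-iodopent-3-en-1-yl]oxiran-2-yl}methyl acetate
Product: 17 {(2R,3R)-3-[2-(tert-butyldimethylsilyloxy)-4,4-dimethoxybutyl]-2-[(E)-4-iodopent-3-en-1-yl]oxiran-2-yl}methyl acetate (C7 epimers)
Conditions: TBSCl, imidazole, DMF, rt
Reagents that add atoms: tert-butyldimethylsilyl chloride, CC(C)(C)[Si](C)(C)Cl
Why: Silylation of the secondary alcohol under basic conditions blocks cyclisation of the hydroxyl onto the oxirane and gives a group that survives steps 12 to 16.

Step 12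
Reactants: 17 {(2R,3R)-3-[2-(tert-butyldimethylsilyloxy)-4,4-dimethoxybutyl]-2-[(E)-4-iodopent-3-en-1-yl]oxiran-2-yl}methyl acetate
Product: 18 {(2R,3R)-3-[2-(tert-butyldimethylsilyloxy)-4-oxobutyl]-2-[(E)-4-iodopent-3-en-1-yl]oxiran-2-yl}methyl acetate (C7 epimers)
Conditions: pyridinium p-toluenesulfonate (cat.), acetone–H2O, rt to 40 °C
Reagents that add atoms: water, O
Why: Mild acid-catalysed hydrolysis of the dimethyl acetal; the oxirane is deactivated towards ionisation at C4 by the acyloxymethyl group and a secondary TBS ether tolerates this acid, and the β-silyloxy aldehyde is used without delay.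

Step 13
Reactants: 18 {(2R,3R)-3-[2-(tert-butyldimethylsilyloxy)-4-oxobutyl]-2-[(E)-4-iodopent-3-en-1-yl]oxiran-2-yl}methyl acetate
Product: 19 (E,4R,5R)-4-(acetoxymethyl)-7-(tert-butyldimethylsilyloxy)-4,5-epoxy-10-methylcyclodec-1(10)-en-9-ol (target numbering; C7 and C9 epimers)
Conditions: CrCl2 (8 equiv), NiCl2 (2 mol%), DMSO–THF, rt, slow addition, high dilution
Reagents that add atoms: none
Why: Nozaki–Hiyama–Kishi reaction: nickel inserts into the C10–I bond, the alkenyl group passes to trivalent chromium and adds only to the aldehyde, forming C9–C10 and the ten-membered ring with retention of the (E)-geometry; the C9 configuration is left open here because it is reset in steps 14 and 15.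

Step 14
Reactants: 19 (E,4R,5R)-4-(acetoxymethyl)-7-(tert-butyldimethylsilyloxy)-4,5-epoxy-10-methylcyclodec-1(10)-en-9-ol
Product: 20 (E,4R,5R)-4-(acetoxymethyl)-7-(tert-butyldimethylsilyloxy)-4,5-epoxy-10-methylcyclodec-1(10)-en-9-one (C7 epimers)
Conditions: Dess–Martin periodinane, NaHCO3, CH2Cl2, 0 °C to rt
Reagents that add atoms: none
Why: Neutral oxidation of the allylic alcohol to the enone merges the C9 epimers; C7 is a silyl ether, so no 1,3-dicarbonyl arises.

Step 15
Reactants: 20 (E,4R,5R)-4-(acetoxymethyl)-7-(tert-butyldimethylsilyloxy)-4,5-epoxy-10-methylcyclodec-1(10)-en-9-one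
Product: 21 (E,4R,5R,9R)-4-(acetoxymethyl)-7-(tert-butyldimethylsilyloxy)-4,5-epoxy-10-methylcyclodec-1(10)-en-9-ol (C7 epimers)
Conditions: (S)-2-methyl-CBS-oxazaborolidine (0.3 equiv), BH3·SMe2, THF, −30 °C; MeOH
Reagents that add atoms: none
Why: Corey–Bakshi–Shibata reduction under reagent control: the alkenyl carbon C10 acts as the large group and C8H2 as the small one, so the (S)-catalyst should deliver hydride to the face that gives the (9R)-carbinol needed for the tether.

Step 16
Reactants: 21 (E,4R,5R,9R)-4-(acetoxymethyl)-7-(tert-butyldimethylsilyloxy)-4,5-epoxy-10-methylcyclodec-1(10)-en-9-ol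
Product: 22 (E,4R,5R,9R)-4-(acetoxymethyl)-7-(tert-butyldimethylsilyloxy)-4,5-epoxy-10-methylcyclodec-1(10)-en-9-yl 2,2-dichloropropanoate (C7 epimers)
Conditions: 2,2-dichloropropanoyl chloride, pyridine, DMAP (cat.), CH2Cl2, 0 °C
Reagents that add atoms: 2,2-dichloropropanoyl chloride, CC(Cl)(Cl)C(Cl)=O
Why: Acylation of the hindered secondary alcohol with a reactive acid chloride that has no α-hydrogen and so cannot form a ketene; C9 is not touched.

Step 17
Reactants: 22 (E,4R,5R,9R)-4-(acetoxymethyl)-7-(tert-butyldimethylsilyloxy)-4,5-epoxy-10-methylcyclodec-1(10)-en-9-yl 2,2-dichloropropanoate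
Product: 23 (E,4R,5R,9R)-4-(acetoxymethyl)-4,5-epoxy-7-hydroxy-10-methylcyclodec-1(10)-en-9-yl 2,2-dichloropropanoate (C7 epimers)
Conditions: HF·pyridine, pyridine, THF, 0 °C to rt
Reagents that add atoms: none
Why: Fluoride cleavage of the silyl ether in a pyridine-buffered medium avoids the acyl migration from O9 to O7 and the ester cleavage that a basic fluoride source would cause.

Step 18
Reactants: 23 (E,4R,5R,9R)-4-(acetoxymethyl)-4,5-epoxy-7-hydroxy-10-methylcyclodec-1(10)-en-9-yl 2,2-dichloropropanoate
Product: 24 (E,4R,5R,9R)-4-(acetoxymethyl)-4,5-epoxy-10-methyl-7-oxocyclodec-1(10)-en-9-yl 2,2-dichloropropanoate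
Conditions: Dess–Martin periodinane, NaHCO3, CH2Cl2, 0 °C to rt; used crude
Reagents that add atoms: none
Why: Neutral oxidation merges the C7 epimers into one ketone; 24 has leaving groups β to both α-carbons of the ketone and is therefore taken on without chromatography.

Step 19
Reactants: 24 (E,4R,5R,9R)-4-(acetoxymethyl)-4,5-epoxy-10-methyl-7-oxocyclodec-1(10)-en-9-yl 2,2-dichloropropanoate
Product: 25 bridged chlorohydrin δ-lactone (O9–C12(=O)–C11–C7 bridge; 7-hydroxy, 11-chloro, 11-methyl; 4R,5R,7R,9R,11R)
Conditions: SmI2 (2.0 equiv, added slowly), THF, −78 °C; sat. aq. NH4Cl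
Reagents that add atoms: none
Why: SmI2 reduces a C–Cl bond of the α,α-dichloro ester much faster than the dialkyl ketone and gives a trivalent samarium chloro-enolate without base; this adds to C7 in an intramolecular Reformatsky-type aldol through a samarium chelate, forming C7–C11 and the six-membered lactone, and the three-atom bridge can reach C7 only from the side of O9, so the (9R)-centre sets C7; exact stoichiometry avoids further reduction of the chlorohydrin.

Step 20
Reactants: 25 bridged chlorohydrin δ-lactone
Product: 26 bridged epoxy δ-lactone (4R,5R,7R,9R,11S)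
Conditions: KN(SiMe3)2 (1.05 equiv), THF, −78 to −20 °C
Reagents that add atoms: none
Why: Second stage of a Darzens reaction: the C7 alkoxide displaces chloride at C11 with inversion (3-exo-tet), and the oxirane can only be cis-fused on the lactone, so C11 follows from C7; the ketone is gone at this stage, so a strong base is tolerated.

Step 21
Reactants: 26 bridged epoxy δ-lactone
Product: 27 (4R,5R,7R,9R,11R)-4,5:7,11-diepoxygermacr-1(10)E-ene-9,12,15-triol
Conditions: LiBH4, THF, 0 °C to rt
Reagents that add atoms: none
Why: LiBH4 reduces the lactone to the C12 primary alcohol and the C9 alcohol and also cleaves the C15 acetate; without a Lewis acid the oxiranes are not opened, and Payne equilibria favour the more substituted oxiranes already present.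

Step 22
Reactants: 27 (4R,5R,7R,9R,11R)-4,5:7,11-diepoxygermacr-1(10)E-ene-9,12,15-triol
Product: 28 (4R,5R,7R,9R,11R)-12,15-diacetoxy-4,5:7,11-diepoxygermacr-1(10)E-en-9-ol
Conditions: AcCl (2.1 equiv), 2,4,6-collidine, CH2Cl2, −78 to −40 °C
Reagents that add atoms: acetyl chloride, CC(Cl)=O
Why: Acetyl chloride with a hindered pyridine base at low temperature acylates primary alcohols in preference to a secondary one; the C9 carbinol is secondary, allylic and flanked by the ring.

Step 23
Reactants: 28 (4R,5R,7R,9R,11R)-12,15-diacetoxy-4,5:7,11-diepoxygermacr-1(10)E-en-9-ol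
Product: 29 (4R,5R,7S,11R)-12,15-diacetoxy-4,5:7,11-diepoxygermacr-1(10)E-en-9-one (target)
Conditions: Dess–Martin periodinane, NaHCO3, CH2Cl2, 0 °C to rt
Reagents that add atoms: none
Why: Neutral oxidation of the allylic alcohol gives the enone as the last step, so the base-labile β,γ-epoxy ketone never meets a base; the C7 descriptor changes from R to S only because C8 gains priority.

## Compound list

1 | pent-3-yn-1-ol | CC#CCCO | starting material
2 | bis-zirconated alkenylzirconocene (chlorozirconocene alkoxide of (E)-4-(chlorozirconocenyl)pent-3-en-1-ol) | C/C(=C\CCO[Zr](Cl)(C1C=CC=C1)C1C=CC=C1)[Zr](Cl)(C1C=CC=C1)C1C=CC=C1 | intermediate (not isolated)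
3 | (E)-4-iodopent-3-en-1-ol | OCC/C=C(\C)I | intermediate
4 | (E)-2,5-diiodopent-2-ene | ICC/C=C(\C)I | intermediate
5 | triethyl phosphonoacetate | CCOC(=O)CP(=O)(OCC)OCC | starting material
6 | ethyl (E)-2-(diethoxyphosphoryl)-6-iodohept-5-enoate (racemic) | CCOC(=O)C(CC/C=C(\C)I)P(=O)(OCC)OCC | intermediate
7 | ethyl (E)-6-iodo-2-methylidenehept-5-enoate | CCOC(=O)C(=C)CC/C=C(\C)I | intermediate
8 | (E)-6-iodo-2-methylidenehept-5-en-1-ol | OCC(=C)CC/C=C(\C)I | intermediate
9 | (R)-{2-[(E)-4-iodopent-3-en-1-yl]oxiran-2-yl}methanol | OC[C@]1(CC/C=C(\C)I)CO1 | intermediate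
10 | (S)-2-[(E)-4-iodopent-3-en-1-yl]oxirane-2-carbaldehyde | O=C[C@]1(CC/C=C(\C)I)CO1 | intermediate
11 | 4,4-dimethoxybutan-2-one | CC(=O)CC(OC)OC | starting material
12 | bromomagnesium 4,4-dimethoxybut-1-en-2-olate | C=C(O[Mg]Br)CC(OC)OC | intermediate (not isolated)
13 | bromomagnesium alkoxide of (5R)-5-hydroxy-5-{(2S)-2-[(E)-4-iodopent-3-en-1-yl]oxiran-2-yl}-1,1-dimethoxypentan-3-one | Br[Mg]O[C@@H]([C@]1(CC/C=C(\C)I)CO1)CC(=O)CC(OC)OC | intermediate (not isolated)
14 | 1-{(2R,3R)-3-(hydroxymethyl)-3-[(E)-4-iodopent-3-en-1-yl]oxiran-2-yl}-4,4-dimethoxybutan-2-one | OC[C@@]1(CC/C=C(\C)I)O[C@@H]1CC(=O)CC(OC)OC | intermediate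
15 | {(2R,3R)-3-(4,4-dimethoxy-2-oxobutyl)-2-[(E)-4-iodopent-3-en-1-yl]oxiran-2-yl}methyl acetate | CC(=O)OC[C@@]1(CC/C=C(\C)I)O[C@@H]1CC(=O)CC(OC)OC | intermediate
16 | {(2R,3R)-3-(2-hydroxy-4,4-dimethoxybutyl)-2-[(E)-4-iodopent-3-en-1-yl]oxiran-2-yl}methyl acetate (C7 epimers) | CC(=O)OC[C@@]1(CC/C=C(\C)I)O[C@@H]1CC(O)CC(OC)OC | intermediate
17 | {(2R,3R)-3-[2-(tert-butyldimethylsilyloxy)-4,4-dimethoxybutyl]-2-[(E)-4-iodopent-3-en-1-yl]oxiran-2-yl}methyl acetate (C7 epimers) | CC(=O)OC[C@@]1(CC/C=C(\C)I)O[C@@H]1CC(O[Si](C)(C)C(C)(C)C)CC(OC)OC | intermediate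
18 | {(2R,3R)-3-[2-(tert-butyldimethylsilyloxy)-4-oxobutyl]-2-[(E)-4-iodopent-3-en-1-yl]oxiran-2-yl}methyl acetate (C7 epimers) | CC(=O)OC[C@@]1(CC/C=C(\C)I)O[C@@H]1CC(O[Si](C)(C)C(C)(C)C)CC=O | intermediate
19 | (E,4R,5R)-4-(acetoxymethyl)-7-(tert-butyldimethylsilyloxy)-4,5-epoxy-10-methylcyclodec-1(10)-en-9-ol (C7 and C9 epimers) | CC(=O)OC[C@]12CC/C=C(\C)C(O)CC(O[Si](C)(C)C(C)(C)C)C[C@H]1O2 | intermediate
20 | (E,4R,5R)-4-(acetoxymethyl)-7-(tert-butyldimethylsilyloxy)-4,5-epoxy-10-methylcyclodec-1(10)-en-9-one (C7 epimers) | CC(=O)OC[C@]12CC/C=C(\C)C(=O)CC(O[Si](C)(C)C(C)(C)C)C[C@H]1O2 | intermediate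
21 | (E,4R,5R,9R)-4-(acetoxymethyl)-7-(tert-butyldimethylsilyloxy)-4,5-epoxy-10-methylcyclodec-1(10)-en-9-ol (C7 epimers) | CC(=O)OC[C@]12CC/C=C(\C)[C@H](O)CC(O[Si](C)(C)C(C)(C)C)C[C@H]1O2 | intermediate
22 | (E,4R,5R,9R)-4-(acetoxymethyl)-7-(tert-butyldimethylsilyloxy)-4,5-epoxy-10-methylcyclodec-1(10)-en-9-yl 2,2-dichloropropanoate (C7 epimers) | CC(=O)OC[C@]12CC/C=C(\C)[C@H](OC(=O)C(C)(Cl)Cl)CC(O[Si](C)(C)C(C)(C)C)C[C@H]1O2 | intermediate
23 | (E,4R,5R,9R)-4-(acetoxymethyl)-4,5-epoxy-7-hydroxy-10-methylcyclodec-1(10)-en-9-yl 2,2-dichloropropanoate (C7 epimers) | CC(=O)OC[C@]12CC/C=C(\C)[C@H](OC(=O)C(C)(Cl)Cl)CC(O)C[C@H]1O2 | intermediate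
24 | (E,4R,5R,9R)-4-(acetoxymethyl)-4,5-epoxy-10-methyl-7-oxocyclodec-1(10)-en-9-yl 2,2-dichloropropanoate | CC(=O)OC[C@]12CC/C=C(\C)[C@H](OC(=O)C(C)(Cl)Cl)CC(=O)C[C@H]1O2 | intermediate
25 | bridged chlorohydrin δ-lactone (4R,5R,7R,9R,11R): lactone O9–C12(=O)–C11(Cl)(CH3)–C7(OH), 4,5-oxirane, C15 acetate, (E)-C1=C10 | CC(=O)OC[C@]12CC/C=C(\C)[C@@H]3OC(=O)[C@](C)(Cl)[C@@](O)(C3)C[C@H]1O2 | intermediate
26 | bridged epoxy δ-lactone (4R,5R,7R,9R,11S): lactone O9–C12(=O)–C11, 7,11-oxirane, 4,5-oxirane, C15 acetate, (E)-C1=C10 | CC(=O)OC[C@]12CC/C=C(\C)[C@@H]3OC(=O)[C@@]4(C)O[C@]4(C3)C[C@H]1O2 | intermediate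
27 | (4R,5R,7R,9R,11R)-4,5:7,11-diepoxygermacr-1(10)E-ene-9,12,15-triol | OC[C@]12CC/C=C(\C)[C@H](O)C[C@]3(C[C@H]1O2)O[C@]3(C)CO | intermediate
28 | (4R,5R,7R,9R,11R)-12,15-diacetoxy-4,5:7,11-diepoxygermacr-1(10)E-en-9-ol | CC(=O)OC[C@]12CC/C=C(\C)[C@H](O)C[C@]3(C[C@H]1O2)O[C@]3(C)COC(C)=O | intermediate
29 | (4R,5R,7S,11R)-12,15-diacetoxy-4,5:7,11-diepoxygermacr-1(10)E-en-9-one (CNP0185847.3) | CC(=O)OC[C@]12CC/C=C(\C)C(=O)C[C@]3(C[C@H]1O2)O[C@]3(C)COC(C)=O | target

## Step count and least certain steps

Total: 23 steps. Longest linear sequence: 23 steps (1 to 29); 5 and 11 enter as commercial materials.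

**Step 8 (key step).**
- What may go wrong: poor facial selectivity at C5 if addition through a non-chelated arrangement (enolate passing the oxirane CH2 on the aldehyde-hydrogen side, with the C3 chain next to the carbonyl oxygen) competes, which after the shift would give the ring-trans oxirane; an incomplete Payne shift at the temperature the product tolerates; retro-aldol cleavage or β-elimination of the β,γ-epoxy ketone on warming; bromide opening of the magnesium-activated oxirane.
- Fallback, from phosphonate 6 back to 17, with C4 and C5 set together by a Sharpless epoxidation of a trisubstituted allylic alcohol. Methyl 3,3-dimethoxypropanoate (COC(=O)CC(OC)OC) undergoes Claisen condensation with the lithium enolate of methyl acetate to give methyl 5,5-dimethoxy-3-oxopentanoate F1. NaBH4 gives methyl 3-hydroxy-5,5-dimethoxypentanoate F2, TBSCl and imidazole give the silyl ether F3, and iBu2AlH at −78 °C gives 3-(tert-butyldimethylsilyloxy)-5,5-dimethoxypentanal F4. Horner–Wadsworth–Emmons reaction of the sodium salt of 6 with F4 should give mainly the (E)-enoate F5 (ester trans to C6). iBu2AlH gives the allylic alcohol F6. Epoxidation with Ti(OiPr)4, D-(−)-diisopropyl tartrate and tBuOOH gives the (4R,5R)-epoxy alcohol F7, and acetylation returns to 17.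

**Step 13.**
- What may go wrong: intermolecular coupling outrunning closure of the strained ten-membered ring, or protonation of the alkenylchromium species before it reaches the aldehyde.
- Fallback, from aldehyde 18 back to enone 20, closing the same bond by acyl–alkenyl coupling so that step 14 is not needed. Pinnick oxidation (NaClO2, NaH2PO4, 2-methylbut-2-ene) gives the carboxylic acid F8. Ethanethiol with dicyclohexylcarbodiimide gives the S-ethyl thioester F9. Hexamethylditin with Pd(PPh3)4 converts the alkenyl iodide into the trimethylstannane F10. Liebeskind–Srogl coupling at high dilution (Pd2(dba)3, tri(2-furyl)phosphine, copper thiophene-2-carboxylate with monovalent copper) joins C9 to C10 and gives 20.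

**Step 19.**
- What may go wrong: reduction of the C7 ketone or loss of the C9 carboxylate by β-elimination competing with the transannular addition; formation of the C11 epimer with chlorine syn to O7, which cannot close in step 20.
- Fallback, from 21 back to 26, by Reformatsky reaction, dehydration and epoxidation. 2-Bromopropanoyl bromide and pyridine give the bromo ester F11. HF·pyridine gives the C7 alcohol F12 and Dess–Martin periodinane the ketone F13. SmI2 at −78 °C effects the intramolecular Reformatsky reaction of the α-bromo ester to the bridged β-hydroxy lactone F14. Mesylation with MsCl and Et3N followed by DBU gives the α,β-unsaturated lactone F15 (C7=C11). Lithium tert-butylperoxide (from tBuOOH and nBuLi, THF, −20 °C) epoxidises F15 from the face away from the seven-atom ring bridge, which is the face required, and gives 26.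

**Step 20.**
- What may go wrong: retro-aldol cleavage of the tertiary alkoxide with decomposition of the regenerated ketone, or no closure when chlorine is not anti to O7.
- Fallback, from 25 back to 26: two further equivalents of SmI2 reduce the remaining C–Cl bond and expel the C7 oxygen, a reductive β-elimination that does not depend on the C11 configuration. This gives the unsaturated lactone F15, the same compound as in the fallback to step 19, which is epoxidised as described there.

## Further compounds

F1 | step 8 | methyl 5,5-dimethoxy-3-oxopentanoate | COC(=O)CC(=O)CC(OC)OC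
F2 | step 8 | methyl 3-hydroxy-5,5-dimethoxypentanoate (racemic) | COC(=O)CC(O)CC(OC)OC
F3 | step 8 | methyl 3-(tert-butyldimethylsilyloxy)-5,5-dimethoxypentanoate (racemic) | COC(=O)CC(O[Si](C)(C)C(C)(C)C)CC(OC)OC
F4 | step 8 | 3-(tert-butyldimethylsilyloxy)-5,5-dimethoxypentanal (racemic) | O=CCC(O[Si](C)(C)C(C)(C)C)CC(OC)OC
F5 | step 8 | ethyl (2E)-5-(tert-butyldimethylsilyloxy)-2-[(E)-4-iodopent-3-en-1-yl]-7,7-dimethoxyhept-2-enoate | CCOC(=O)/C(CC/C=C(\C)I)=C/CC(O[Si](C)(C)C(C)(C)C)CC(OC)OC
F6 | step 8 | (2E)-5-(tert-butyldimethylsilyloxy)-2-[(E)-4-iodopent-3-en-1-yl]-7,7-dimethoxyhept-2-en-1-ol | OC/C(CC/C=C(\C)I)=C/CC(O[Si](C)(C)C(C)(C)C)CC(OC)OC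
F7 | step 8 | {(2R,3R)-3-[2-(tert-butyldimethylsilyloxy)-4,4-dimethoxybutyl]-2-[(E)-4-iodopent-3-en-1-yl]oxiran-2-yl}methanol (C7 epimers) | OC[C@@]1(CC/C=C(\C)I)O[C@@H]1CC(O[Si](C)(C)C(C)(C)C)CC(OC)OC
F8 | step 13 | 4-{(2R,3R)-3-(acetoxymethyl)-3-[(E)-4-iodopent-3-en-1-yl]oxiran-2-yl}-3-(tert-butyldimethylsilyloxy)butanoic acid (C7 epimers) | CC(=O)OC[C@@]1(CC/C=C(\C)I)O[C@@H]1CC(O[Si](C)(C)C(C)(C)C)CC(=O)O
F9 | step 13 | S-ethyl thioester of F8 | CC(=O)OC[C@@]1(CC/C=C(\C)I)O[C@@H]1CC(O[Si](C)(C)C(C)(C)C)CC(=O)SCC
F10 | step 13 | S-ethyl thioester with (E)-4-(trimethylstannyl)pent-3-en-1-yl chain | CC(=O)OC[C@@]1(CC/C=C(\C)[Sn](C)(C)C)O[C@@H]1CC(O[Si](C)(C)C(C)(C)C)CC(=O)SCC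
F11 | step 19 | (E,4R,5R,9R)-4-(acetoxymethyl)-7-(tert-butyldimethylsilyloxy)-4,5-epoxy-10-methylcyclodec-1(10)-en-9-yl 2-bromopropanoate | CC(=O)OC[C@]12CC/C=C(\C)[C@H](OC(=O)C(C)Br)CC(O[Si](C)(C)C(C)(C)C)C[C@H]1O2
F12 | step 19 | (E,4R,5R,9R)-4-(acetoxymethyl)-4,5-epoxy-7-hydroxy-10-methylcyclodec-1(10)-en-9-yl 2-bromopropanoate | CC(=O)OC[C@]12CC/C=C(\C)[C@H](OC(=O)C(C)Br)CC(O)C[C@H]1O2
F13 | step 19 | (E,4R,5R,9R)-4-(acetoxymethyl)-4,5-epoxy-10-methyl-7-oxocyclodec-1(10)-en-9-yl 2-bromopropanoate | CC(=O)OC[C@]12CC/C=C(\C)[C@H](OC(=O)C(C)Br)CC(=O)C[C@H]1O2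
F14 | step 19 | bridged β-hydroxy δ-lactone (7-hydroxy, 11-methyl, C11 epimers) | CC(=O)OC[C@]12CC/C=C(\C)[C@@H]3OC(=O)C(C)[C@@](O)(C3)C[C@H]1O2
F15 | step 19 | bridged α,β-unsaturated δ-lactone (C7=C11) | CC(=O)OC[C@]12CC/C=C(\C)[C@@H]3OC(=O)C(C)=C(C3)C[C@H]1O2
F0 | step 20 | none | none
A1 | alternative 1 | ten-membered triene ketal bis-PMB ether | COc1ccc(COC/C2=C/C/C(=C(\C)COCc3ccc(OC)cc3)CC4(OCCO4)/C(C)=C/CC2)cc1
A2 | alternative 2 | bridged epoxy lactone | CC(=O)OC[C@]12CC/C=C(\C)[C@@H]3OC(=O)[C@@]4(C)O[C@]4(C3)C[C@H]1O2
A3 | alternative 3 | (E)-enone, ring-cis cyclodecadienone | CC(C)[Si](C(C)C)(C(C)C)OC/C1=C/C[C@@H](O[Si](C)(C)C(C)(C)C)CC(=O)/C(C)=C/CC1
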